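**Retrosynthetic overview**
- The (7Z,5E)-dienone O=C9–C8=C7–C6=C5 is the open valence isomer of a 2H-pyran (ring atoms: the C9 oxygen, C9, C8, C7, C6, C5, fused to the cyclopentene at C8–C9). This latent six-membered ring is the feature the key step uses.
- C6–C7 is cut to an enolised α-formyl ketone (C7 aldehyde carbon on C8, enol oxygen on C9; C7–C20) and an (E)-alkenylphosphonium salt (C1–C6). Oxa-Michael addition, intramolecular Wittig (C6=C7) and 6π ring opening should give the C6–C7 bond, 7Z and 5E in one operation.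
- The ring fragment comes from (R)-4-silyloxycyclopentenone: anti 1,2-addition of a (Z)-octenylbarium sets C12, desilylation/oxidation moves the carbonyl to C9, Br enters at C10 through the epoxy ketone, and C7 by formylation at C8.
- Ring order: the carbocycle is present from the start; the only ring made is the temporary 2H-pyran, closed and reopened in the key step. End game: desilylation and acetylation of the C12 alcohol.

Key step: step 10

Remark: prostanoid numbering (C1 = ester carbon, C20 = chain methyl) is used for atoms; compounds 1, 3, 15 and 16 are taken as commercially available.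

Step 1
Reactants: 1 (Z)-oct-2-en-1-ol
Product: 2 (Z)-1-chlorooct-2-ene
Conditions: NCS, Me2S, CH2Cl2, −20 to 0 °C
Reagents that add atoms: N-chlorosuccinimide, O=C1CCC(=O)N1Cl
Why: Corey–Kim chlorination of a primary allylic alcohol goes by SN2 displacement of the alkoxysulfonium ion, so the Z double bond should be kept and no allylic transposition is expected.

Step 2
Reactants: 2 (Z)-1-chlorooct-2-ene; 3 (R)-4-[(tert-butyldimethylsilyl)oxy]cyclopent-2-en-1-one
Product: 5 (1S,4R)-4-[(tert-butyldimethylsilyl)oxy]-1-[(2Z)-oct-2-en-1-yl]cyclopent-2-en-1-ol, via (Z)-oct-2-enylbarium chloride 4 (not isolated)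
Conditions: Ba* (from BaI2 and lithium biphenylide), THF, −78 °C; then 3, −78 °C
Reagents that add atoms: none
Why: Allylbarium carbonyl addition (Yamamoto) reacts at the α-carbon with retention of the Z geometry and 1,2 on the enone; approach anti to the C4 silyloxy group should set the new tertiary carbinol centre (future C12) with OH cis to OTBS.

Step 3
Reactants: 5 (1S,4R)-4-[(tert-butyldimethylsilyl)oxy]-1-[(2Z)-oct-2-en-1-yl]cyclopent-2-en-1-ol
Product: 6 (1S,4R)-1-[(2Z)-oct-2-en-1-yl]cyclopent-2-ene-1,4-diol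
Conditions: TBAF, THF, 0 °C to rt
Reagents that add atoms: none
Why: Fluoride cleavage of the secondary TBS ether; no stereocentre is touched.

Step 4
Reactants: 6 (1S,4R)-1-[(2Z)-oct-2-en-1-yl]cyclopent-2-ene-1,4-diol
Product: 7 (4S)-4-hydroxy-4-[(2Z)-oct-2-en-1-yl]cyclopent-2-en-1-one
Conditions: MnO2, CH2Cl2, rt
Reagents that add atoms: none
Why: Chemoselective MnO2 oxidation of the secondary allylic alcohol (the tertiary one cannot be oxidised) places the carbonyl at the future C9; the relay stereocentre is spent and the tertiary centre carries the chirality alone.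

Step 5
Reactants: 7 (4S)-4-hydroxy-4-[(2Z)-oct-2-en-1-yl]cyclopent-2-en-1-one
Product: 8 (4S)-4-[(2Z)-oct-2-en-1-yl]-4-[(triethylsilyl)oxy]cyclopent-2-en-1-one
Conditions: TESOTf, 2,6-lutidine, CH2Cl2, −78 to 0 °C
Reagents that add atoms: triethylsilyl trifluoromethanesulfonate, CC[Si](CC)(CC)OS(=O)(=O)C(F)(F)F
Why: Silyl triflate silylation of a hindered tertiary alcohol; the ether blocks retro-aldol opening of the β-hydroxy ketone in the basic steps that follow.

Step 6
Reactants: 8 (4S)-4-[(2Z)-oct-2-en-1-yl]-4-[(triethylsilyl)oxy]cyclopent-2-en-1-one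
Product: 9 (4S)-4-[(2Z)-oct-2-en-1-yl]-4-[(triethylsilyl)oxy]-6-oxabicyclo[3.1.0]hexan-2-one (both epoxide diastereomers)
Conditions: 30% H2O2, NaOH (cat.), MeOH, 0 °C
Reagents that add atoms: hydrogen peroxide, OO
Why: Weitz–Scheffer nucleophilic epoxidation attacks only the electron-poor enone double bond and leaves the isolated Z-alkene alone; the epoxide configuration does not matter because both carbons return to sp2 in step 7.

Step 7
Reactants: 9 (4S)-4-[(2Z)-oct-2-en-1-yl]-4-[(triethylsilyl)oxy]-6-oxabicyclo[3.1.0]hexan-2-one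
Product: 12 (4S)-2-bromo-4-[(2Z)-oct-2-en-1-yl]-4-[(triethylsilyl)oxy]cyclopent-2-en-1-one, via bromohydrin 10 (not isolated), via bromohydrin mesylate 11 (not isolated)
Conditions: LiBr, AcOH, THF, 0 °C to rt; then MsCl, Et3N, CH2Cl2, 0 °C
Reagents that add atoms: lithium bromide, [Li+].[Br-]
Why: Acid-assisted SN2 opening of the α,β-epoxy ketone by bromide at the α-carbon (the β-carbon is neopentyl-like next to the quaternary centre), then mesylation and E1cB loss of the β-mesylate should give the α-bromo enone without electrophilic bromine, which would attack the Z-alkene.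

Step 8
Reactants: 12 (4S)-2-bromo-4-[(2Z)-oct-2-en-1-yl]-4-[(triethylsilyl)oxy]cyclopent-2-en-1-one
Product: 14 (4R,5Z)-2-bromo-5-(hydroxymethylidene)-4-[(2Z)-oct-2-en-1-yl]-4-[(triethylsilyl)oxy]cyclopent-2-en-1-one, via lithium enolate 13 (not isolated)
Conditions: LDA, THF, −78 °C; CF3CH2OCHO, −78 to −20 °C; aq. HCl work-up
Reagents that add atoms: 2,2,2-trifluoroethyl formate, O=COCC(F)(F)F
Why: Kinetic deprotonation at the only enolisable position (C8) and Claisen-type C-formylation with trifluoroethyl formate should give the α-formyl ketone as its chelated Z-hydroxymethylene tautomer; C12 is untouched (its descriptor changes only because C8 becomes sp2).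

Step 9
Reactants: 15 methyl hex-5-ynoate; 16 triphenylphosphine
Product: 17 [(1E)-6-methoxy-6-oxohex-1-en-1-yl]triphenylphosphonium methanesulfonate
Conditions: MsOH, [RhCl(cod)]2 (cat.), THF, reflux
Reagents that add atoms: methanesulfonic acid, CS(=O)(=O)O
Why: Rhodium-catalysed anti-Markovnikov hydrophosphoniation of a terminal alkyne (addition of PPh3 and a strong acid) should give the (E)-alk-1-enylphosphonium salt; the ester is inert.

Step 10
Reactants: 14 (4R,5Z)-2-bromo-5-(hydroxymethylidene)-4-[(2Z)-oct-2-en-1-yl]-4-[(triethylsilyl)oxy]cyclopent-2-en-1-one; 17 [(1E)-6-methoxy-6-oxohex-1-en-1-yl]triphenylphosphonium methanesulfonate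
Product: 21 methyl (5E,7Z,12R,14Z)-10-bromo-9-oxo-12-[(triethylsilyl)oxy]prosta-5,7,10,14-tetraen-1-oate, via caesium enolate 18 (not isolated), via β-oxy ylide 19 (not isolated), via 2H-pyran 20 (not isolated)
Conditions: Cs2CO3 (1.0 equiv), 4 Å MS, DMF, 60 °C
Reagents that add atoms: none
Why: Proposed new method: the caesium enolate 18 of the α-formyl ketone should add reversibly through its C9 oxygen to the β-carbon (C5) of alkenylphosphonium salt 17 (oxa-Michael) to give ylide 19, whose carbanion C6 attacks the freed C7 aldehyde in an intramolecular Wittig olefination that makes the C6–C7 bond, expels Ph3P=O and leaves 2H-pyran 20, which opens at once by thermal 6π electrocyclic ring opening to dienone 21. The closest known reaction type is the Schweizer synthesis of 2H-chromenes from salicylaldehyde anions and vinyl- or propenyl-phosphonium salts; new are the non-aromatic enol partner and the ring opening, which a chromene cannot undergo without losing aromaticity. The only ring closed is the pyran (6-exo-trig attack of the ylide on the aldehyde, then oxaphosphetane collapse), and it is removed again in the same flask by disrotatory ring opening. No new stereocentre survives (C5 of 19 and 20 is transient, C12 is not touched); 7Z is dictated by the ring, because C6 and the C9 oxygen were cis members of the pyran, and 5E by outward rotation of the C5 chain during opening, with the pyran–dienone equilibrium pulled to the open form by the return of the cyclopentenone carbonyl. The selectivity needed is C9–O attack over C8 or formyl-O attack: the additions are reversible, the C8 adduct cannot olefinate without forming a four-membered ring, and the formyl-O adduct would have to olefinate the hindered vinylogous-ester ketone, so the fast aldehyde Wittig of 19 should drain the equilibrium. Exactly one equivalent of base is used so that no free base isomerises 17 to its allyl ylide.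

Step 11
Reactants: 21 methyl (5E,7Z,12R,14Z)-10-bromo-9-oxo-12-[(triethylsilyl)oxy]prosta-5,7,10,14-tetraen-1-oate
Product: 22 methyl (5E,7Z,12R,14Z)-10-bromo-12-hydroxy-9-oxoprosta-5,7,10,14-tetraen-1-oate
Conditions: HF·pyridine, THF, 0 °C
Reagents that add atoms: none
Why: Acidic fluoride desilylation of the tertiary TES ether under non-basic, non-nucleophilic conditions, so that the 7Z dienone should not be isomerised.

Step 12
Reactants: 22 methyl (5E,7Z,12R,14Z)-10-bromo-12-hydroxy-9-oxoprosta-5,7,10,14-tetraen-1-oate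
Product: 23 methyl (5E,7Z,12R,14Z)-12-acetoxy-10-bromo-9-oxoprosta-5,7,10,14-tetraen-1-oate (target)
Conditions: Ac2O, DMAP (cat.), pyridine, CH2Cl2, 0 °C to rt
Reagents that add atoms: acetic anhydride, CC(=O)OC(C)=O
Why: DMAP-catalysed acylation of the tertiary alcohol; only the O–H bond reacts, so the C12 configuration is retained.

**Compound list**
1 | (Z)-oct-2-en-1-ol | CCCCC/C=C\CO | starting material
2 | (Z)-1-chlorooct-2-ene | CCCCC/C=C\CCl | intermediate
3 | (R)-4-[(tert-butyldimethylsilyl)oxy]cyclopent-2-en-1-one | O=C1C=C[C@H](O[Si](C)(C)C(C)(C)C)C1 | starting material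
4 | (Z)-oct-2-enylbarium chloride | CCCCC/C=C\C[Ba]Cl | intermediate
5 | (1S,4R)-4-[(tert-butyldimethylsilyl)oxy]-1-[(2Z)-oct-2-en-1-yl]cyclopent-2-en-1-ol | CCCCC/C=C\C[C@@]1(O)C=C[C@H](O[Si](C)(C)C(C)(C)C)C1 | intermediate
6 | (1S,4R)-1-[(2Z)-oct-2-en-1-yl]cyclopent-2-ene-1,4-diol | CCCCC/C=C\C[C@@]1(O)C=C[C@H](O)C1 | intermediate
7 | (4S)-4-hydroxy-4-[(2Z)-oct-2-en-1-yl]cyclopent-2-en-1-one | CCCCC/C=C\C[C@@]1(O)C=CC(=O)C1 | intermediate
8 | (4S)-4-[(2Z)-oct-2-en-1-yl]-4-[(triethylsilyl)oxy]cyclopent-2-en-1-one | CCCCC/C=C\C[C@@]1(O[Si](CC)(CC)CC)C=CC(=O)C1 | intermediate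
9 | (4S)-4-[(2Z)-oct-2-en-1-yl]-4-[(triethylsilyl)oxy]-6-oxabicyclo[3.1.0]hexan-2-one, epoxide diastereomers | CCCCC/C=C\C[C@@]1(O[Si](CC)(CC)CC)C2OC2C(=O)C1 | intermediate
10 | bromohydrin: (4S)-2-bromo-3-hydroxy-4-[(2Z)-oct-2-en-1-yl]-4-[(triethylsilyl)oxy]cyclopentan-1-one, C2/C3 undefined | CCCCC/C=C\C[C@@]1(O[Si](CC)(CC)CC)C(O)C(Br)C(=O)C1 | intermediate
11 | bromohydrin mesylate: (4S)-2-bromo-3-(methylsulfonyloxy)-4-[(2Z)-oct-2-en-1-yl]-4-[(triethylsilyl)oxy]cyclopentan-1-one | CCCCC/C=C\C[C@@]1(O[Si](CC)(CC)CC)C(OS(C)(=O)=O)C(Br)C(=O)C1 | intermediate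
12 | (4S)-2-bromo-4-[(2Z)-oct-2-en-1-yl]-4-[(triethylsilyl)oxy]cyclopent-2-en-1-one | CCCCC/C=C\C[C@@]1(O[Si](CC)(CC)CC)C=C(Br)C(=O)C1 | intermediate
13 | lithium (3S)-5-bromo-3-[(2Z)-oct-2-en-1-yl]-3-[(triethylsilyl)oxy]cyclopenta-1,4-dien-1-olate (lithium enolate of 12) | CCCCC/C=C\C[C@@]1(O[Si](CC)(CC)CC)C=C(Br)C(O[Li])=C1 | intermediate
14 | (4R,5Z)-2-bromo-5-(hydroxymethylidene)-4-[(2Z)-oct-2-en-1-yl]-4-[(triethylsilyl)oxy]cyclopent-2-en-1-one | CCCCC/C=C\C[C@@]1(O[Si](CC)(CC)CC)C=C(Br)C(=O)/C1=C\O | intermediate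
15 | methyl hex-5-ynoate | COC(=O)CCCC#C | starting material
16 | triphenylphosphine | c1ccc(cc1)P(c1ccccc1)c1ccccc1 | starting material
17 | [(1E)-6-methoxy-6-oxohex-1-en-1-yl]triphenylphosphonium methanesulfonate | COC(=O)CCC/C=C/[P+](c1ccccc1)(c1ccccc1)c1ccccc1.CS(=O)(=O)[O-] | intermediate
18 | caesium enolate of 14 | CCCCC/C=C\C[C@@]1(O[Si](CC)(CC)CC)C=C(Br)C(=O)/C1=C\[O-].[Cs+] | intermediate
19 | β-oxy ylide: C9 enol ether of 14 with the C5 carbon of the chain, formyl group free, ylide at C6 (C5 undefined) | CCCCC/C=C\C[C@@]1(O[Si](CC)(CC)CC)C=C(Br)C(OC(CCCC(=O)OC)C=P(c2ccccc2)(c2ccccc2)c2ccccc2)=C1C=O | intermediate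
20 | 2H-pyran: methyl 4-[(5R)-7-bromo-5-[(2Z)-oct-2-en-1-yl]-5-[(triethylsilyl)oxy]-2,5-dihydrocyclopenta[b]pyran-2-yl]butanoate (C2 of the pyran undefined) | CCCCC/C=C\C[C@@]1(O[Si](CC)(CC)CC)C=C(Br)C2=C1C=CC(CCCC(=O)OC)O2 | intermediate
21 | methyl (5E,7Z,12R,14Z)-10-bromo-9-oxo-12-[(triethylsilyl)oxy]prosta-5,7,10,14-tetraen-1-oate | CCCCC/C=C\C[C@@]1(O[Si](CC)(CC)CC)C=C(Br)C(=O)/C1=C\C=C\CCCC(=O)OC | intermediate
22 | methyl (5E,7Z,12R,14Z)-10-bromo-12-hydroxy-9-oxoprosta-5,7,10,14-tetraen-1-oate | CCCCC/C=C\C[C@@]1(O)C=C(Br)C(=O)/C1=C\C=C\CCCC(=O)OC | intermediate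
23 | methyl (5E,7Z,12R,14Z)-12-acetoxy-10-bromo-9-oxoprosta-5,7,10,14-tetraen-1-oate | CCCCC/C=C\C[C@@]1(OC(C)=O)C=C(Br)C(=O)/C1=C\C=C\CCCC(=O)OC | target

**Step count and risks**
Total step count: 12. Longest linear sequence: 11 steps (steps 1–8 and 10–12; step 9 is the side branch).

Steps most likely to fail:

Step 10 (proposed new method). The oxa-Michael addition of a stabilised vinylogous-acid enolate to a β-alkyl-substituted alkenylphosphonium salt may be too slow or too unfavourable. Prototropic isomerisation of the salt to its allyl isomer, or alkylation at the formyl oxygen followed by olefination of the C9 ketone, could then take over. The fallback uses known chemistry and sets out from 14. Triflation of its lithium chelate (LiHMDS, PhNTf2, THF, −78 °C) should give the (Z)-enol triflate F1, with OTf cis to the C9 carbonyl. Suzuki–Miyaura coupling (Pd(PPh3)4, K3PO4, THF/H2O, rt) with methyl (E)-6-(pinacolboryl)hex-5-enoate F2, made from 15 by zirconocene-catalysed hydroboration with pinacolborane, should proceed with retention at both partners and faster at the vinylogous acyl triflate than at the C10 bromide. It comes back to the route at 21.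

Step 2. The allylbarium may lose regio- or geometric integrity (γ-attack giving the branched carbinol, Z to E equilibration on warming), or facial selectivity may be incomplete. The fallback sets out from 3. Addition of allenylmagnesium bromide (anti to the silyloxy group) should give the homopropargylic alcohol F3. Alkylation of its dianion (n-BuLi, 1-iodopentane, THF/DMPU) should give the oct-2-ynyl carbinol F4. Lindlar semi-hydrogenation then sets the Z-alkene and comes back at 5.

Step 7. Bromide may open the epoxide at the wrong carbon, the acid may remove the silyl ether, or base may cause β-elimination of the silyloxy group from the saturated ketone intermediates. The fallback sets out from 8. Conjugate addition of PhSeSiMe3 (cat. TMSOTf) should give the β-phenylseleno silyl enol ether F5. NBS at −78 °C brominates the enol ether carbon only, giving the α-bromo-β-phenylseleno ketone F6. H2O2 oxidises selenium to the selenoxide F7, whose syn-elimination can only remove the C10 hydrogen; it comes back at 12.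

Further compounds
F1 | step 10 | (4R,5Z)-2-bromo-4-[(2Z)-oct-2-en-1-yl]-4-[(triethylsilyl)oxy]-5-[(trifluoromethylsulfonyloxy)methylidene]cyclopent-2-en-1-one | CCCCC/C=C\C[C@@]1(O[Si](CC)(CC)CC)C=C(Br)C(=O)/C1=C\OS(=O)(=O)C(F)(F)F
F2 | step 10 | methyl (E)-6-(4,4,5,5-tetramethyl-1,3,2-dioxaborolan-2-yl)hex-5-enoate | COC(=O)CCC/C=C/B1OC(C)(C)C(C)(C)O1
F3 | step 2 | (1S,4R)-4-[(tert-butyldimethylsilyl)oxy]-1-(prop-2-yn-1-yl)cyclopent-2-en-1-ol | C#CC[C@@]1(O)C=C[C@H](O[Si](C)(C)C(C)(C)C)C1
F4 | step 2 | (1S,4R)-4-[(tert-butyldimethylsilyl)oxy]-1-(oct-2-yn-1-yl)cyclopent-2-en-1-ol | CCCCCC#CC[C@@]1(O)C=C[C@H](O[Si](C)(C)C(C)(C)C)C1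
F5 | step 7 | β-phenylseleno trimethylsilyl enol ether of 8 | CCCCC/C=C\C[C@@]1(O[Si](CC)(CC)CC)C([Se]c2ccccc2)C=C(O[Si](C)(C)C)C1
F6 | step 7 | (4S)-2-bromo-4-[(2Z)-oct-2-en-1-yl]-3-(phenylselanyl)-4-[(triethylsilyl)oxy]cyclopentan-1-one | CCCCC/C=C\C[C@@]1(O[Si](CC)(CC)CC)C([Se]c2ccccc2)C(Br)C(=O)C1
F7 | step 7 | selenoxide of F6 | CCCCC/C=C\C[C@@]1(O[Si](CC)(CC)CC)C([Se](=O)c2ccccc2)C(Br)C(=O)C1
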